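## The problem

The target is a linear tridepside: three 6-methylsalicylate rings joined head to tail by two aryl ester bonds. The carboxyl of ring A (2-hydroxy-4,5-dimethoxy-6-methylbenzoyl) sits on O4 of ring B, and the carboxyl of ring B sits on O4 of ring C, whose own carboxyl is free. There are no stereocentres, so nothing can be relayed from one centre to another; the whole difficulty is telling seven phenolic oxygens apart (two methyl ethers, two acylated, three free and ortho to a carbonyl). Both acyl donors are 2,6-disubstituted benzoic acids and both acceptors are phenols, so each ester bond is hindered on the acyl side and needs a strongly activated partner. The aryl esters are cleaved or scrambled by hydroxide, alkoxides and amines, and the terminal orsellinic acid unit loses CO2 on heating or in strong acid, so the last operation must be neutral. Ring A carries its two methoxy groups next to the methyl group, a pattern that does not come from orcinol-type materials. The enabling feature is ring C, numbered from its carboxyl-bearing carbon C1: it is a resorcinol whose oxygens at C2 and C4 flank the C3 hydrogen and must end up different. If C2 with its oxygen comes from a ketene carbonyl and C3–C4 with its oxygen from an oxygenated alkyne, the two oxygens are distinct by origin, free at C2 and silylated at C4.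

## Retrosynthesis

Target 29 is taken back to the tribenzyl compound 28 by cutting three benzyl C–O bonds (the ring C benzyl ester and the benzyl ethers on O2 of rings A and B). Hydrogenolysis is the only unmasking that leaves two aryl esters and a salicylic acid untouched, and it removes all three groups in one operation.

Compound 28 is cut at the acyl–oxygen bond between the ring B carbonyl and O4 of ring C, giving the ring C silyl ether 15 and the ring A–ring B acyl fluoride 27. Cutting here rather than at the A–B ester divides the molecule into halves of similar size. It also lets the ring C oxygen arrive as a silyl ether, which is exactly what the ring-forming step delivers. The forward reaction only asks fluoride to unmask the phenoxide in the presence of the acyl fluoride, so no amine or alkoxide is needed.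

Ring C of 15 is cut at C5–C6, C2–C3, C4–C5 and C1–C2, leading to the diazo ketone 10 and ethynyl triisopropylsilyl ether 5. Against functionalising an orsellinate, this builds the ring with O2 free and O4 silylated from the outset, and the two precursors are five- and two-carbon acyclic pieces. The forward step must place the unsubstituted alkyne carbon on the ketene carbonyl carbon and keep the ester away from the ketene.

Diazo ketone 10 is cut at the diazo carbon to the methyl ketone 8, and 8 at its C=C bond to butane-2,3-dione 6 and the stabilised ylide 7. The route from a 2-methylbutenedioic acid through an acid chloride and a diazoalkane was set aside for two reasons. One carboxyl would first have to be esterified selectively, and the doubly activated alkene of the enoyl chloride is itself a dipolarophile toward the diazoalkane. Olefination of a symmetrical diketone poses no regiochemical question, and diazo transfer to the acetyl group avoids diazoalkanes altogether.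

Siloxyalkyne 5 is cut at its terminal C–H to the C-silylated alkyne 4, and 4 at its C–O and O–Si bonds to trimethylsilylacetylene 1. The trimethylsilyl group serves only to give a well-behaved acetylide and ynolate, and it must later be removed without loss of the oxygen-bound silyl group.

Acyl fluoride 27 goes back through acid 26 and aldehydes 25 and 24 to ring A acid 22 and 2,4-dihydroxy-6-methylbenzaldehyde 23, the cut being the A–B acyl–oxygen bond. The aldehyde of 23 is a latent carboxyl that cannot compete as an acyl donor, and its hydrogen bond to the 2-hydroxyl leaves only the 4-hydroxyl to be acylated.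

Ring A acid 22 is cut at C1–CO2H to bromide 20, then at C–Br to benzyl ether 19, at O–benzyl to phenol 18 and at the phenolic C–O bond to 2,3-dimethoxytoluene 16. The adjacent methoxy groups and the methyl group are bought in place. The forward steps must oxygenate the one unhindered ring C–H and then substitute the position between the benzyloxy and methyl groups.

## Roads not taken

Alternative 1: The B–C ester is cut on both sides of its carbonyl carbon, which is supplied as carbon monoxide. Aryl iodide A1 (the ring A ester of a ring B iodide), CO and benzyl orsellinate A2 would be united by Pd(OAc)2 with Xantphos and Et3N. This forms the B1–carbonyl C–C bond and the carbonyl–O4 bond to ring C in one operation and gives A3, which is identical with compound 28.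
- Merits: ring C is simply A2, ring B needs no aldehyde, no oxidation and no acyl fluoride, and the unchelated 4-hydroxyl of A2 reacts ahead of the 2-hydroxyl.
- Weak points: the iodide is flanked by benzyloxy and methyl, so CO insertion and capture of a di-ortho-substituted aroylpalladium by a weakly nucleophilic phenol would need heat and base. Under those conditions the phenoxide of A2 can exchange with the A–B aryl ester already present. The iodide must also be placed regioselectively on an orcinol-derived ring.
- Comparison: this road is shorter by roughly four steps and reaches the same penultimate compound, so it is the better plan on step count. The chosen plan sets against it an ester formation at room temperature from a preformed acyl donor and a phenoxide released in the same flask. It also differentiates the ring C oxygens by construction and not by kinetic selectivity.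

Alternative 2: Ring A is cut at A1–A6 and A3–A4 and built from acyclic esters. The sodium enolate of benzyl acetoacetate A4 would add to methyl (Z)-2-methoxybut-2-enoate A5, and the ketone enolate would then condense on the methyl ester to close the cyclohexanedione A6. Dehydrogenation and O-methylation would follow later.
- Merits: cheap materials, and the awkward methoxy-next-to-methyl pattern of ring A is set in one annulation.
- Weak points: A5 is a β-substituted, α-alkoxy acrylate and a poor Michael acceptor. The aromatisation is an oxidation, and the subsequent methylation must pick O4 of ring A over its chelated O2 and, if done late, over every other phenol in the molecule. Nothing in this step addresses either ester linkage.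
- Comparison: it spends its key step on the ring that 2,3-dimethoxytoluene 16 already provides in four well-precedented steps to acid 22. Its only advantage is cost of materials, which does not outweigh a late oxidation and a late selective methylation.

Alternative 3: Ring B is cut at B1–B2 and B5–B6. (1Z)-1-Methoxy-1,3-bis(trimethylsilyloxy)buta-1,3-diene A7 would add to the but-2-ynoate ester A8 of the ring C phenol, and loss of methanol from the adduct would give the aromatic depside A9. Acylation of its 4-hydroxyl with acid 22 and hydrogenolysis would follow.
- Merits: the hindered B–C ester never has to be made by acylating a phenol with a 2,6-disubstituted acid, since it enters as an unhindered ynoate ester and the ring is grown around it. The regiochemistry of this diene with ynoates is reliable, and the route is shorter than the chosen one.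
- Weak points: a 3-methyl ynoate is a sluggish dienophile, and the moisture-sensitive ketene acetal diene must survive the temperature it needs. Silyl transfer or conjugate addition can consume the aryl ynoate. The cycloaddition also falls late, on a ring C piece that has already cost protecting-group steps.
- Comparison: this road is better at the B–C ester, which is the weakest point of the chosen end game. The chosen plan sets against it a ring construction carried out early on small fragments, and a ring C that needs no separate differentiation of its two hydroxyls.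

Key step: step 5

Assumption: compounds 1, 6, 7, 16 and 23 are taken as purchasable; the trifluoroacetylated ketone 9 is carried forward crude after aqueous work-up and is therefore treated as not isolated.

## Route

Step 1
Reactants: 1 trimethylsilylacetylene
Product: 4 triisopropyl{[(trimethylsilyl)ethynyl]oxy}silane, via lithium (trimethylsilyl)acetylide 2 (not isolated), via lithium 2-(trimethylsilyl)ethynolate 3 (not isolated)
Conditions: n-BuLi, THF, −78 °C; t-BuOOLi (from t-BuOOH and LiN(SiMe3)2, THF, −78 °C), −78 → 0 °C; i-Pr3SiOSO2CF3, −78 → 0 °C
Reagents that add atoms: tert-butyl hydroperoxide, CC(C)(C)OO; triisopropylsilyl trifluoromethanesulfonate, CC(C)[Si](C(C)C)(C(C)C)OS(=O)(=O)C(F)(F)F; n-butyllithium, [Li]CCCC (lithium retained only in 2 and 3)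
Why: Oxidation of a lithium acetylide with lithium tert-butyl peroxide is an established entry to ynolates from terminal alkynes, and the bulky silyl triflate should take the ynolate at oxygen to give an isolable siloxyalkyne. The carbon-bound trimethylsilyl group shields the carbon terminus during this O-silylation.

Step 2
Reactants: 4 triisopropyl{[(trimethylsilyl)ethynyl]oxy}silane
Product: 5 ethynyl triisopropylsilyl ether
Conditions: K2CO3 (0.1 equiv), MeOH/THF, 0 °C, short reaction time
Reagents that add atoms: none
Why: Methoxide-induced protodesilylation of an alkynyl–SiMe3 bond is fast at 0 °C, whereas the hindered O–Si(i-Pr)3 bond should be attacked far more slowly, so the terminal siloxyalkyne should be released selectively. It is used promptly in step 5.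

Step 3
Reactants: 6 butane-2,3-dione; 7 benzyl (triphenylphosphoranylidene)acetate
Product: 8 benzyl (E)-3-methyl-4-oxopent-2-enoate
Conditions: 6 (3 equiv), CH2Cl2, 0 °C → rt
Reagents that add atoms: none
Why: Wittig olefination of one carbonyl of the symmetrical 1,2-diketone by a stabilised ylide; the excess of diketone suppresses double olefination. The E isomer (ester trans to acetyl) is expected to predominate and is purified by chromatography.

Step 4
Reactants: 8 benzyl (E)-3-methyl-4-oxopent-2-enoate
Product: 10 benzyl (E)-5-diazo-3-methyl-4-oxopent-2-enoate, via trifluoroacetyl diketone 9 (not isolated)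
Conditions: LiN(SiMe3)2, THF, −78 °C (8 added to the base); CF3CO2CH2CF3, −78 °C; then MsN3, Et3N, H2O, MeCN, rt, in the dark
Reagents that add atoms: methanesulfonyl azide, CS(=O)(=O)N=[N+]=[N-]; 2,2,2-trifluoroethyl trifluoroacetate, O=C(OCC(F)(F)F)C(F)(F)F (trifluoroacetyl group retained only in 9)
Why: Detrifluoroacetylative diazo transfer: kinetic deprotonation of the acetyl methyl group, Claisen trifluoroacetylation, then diazo transfer from the sulfonyl azide with loss of the trifluoroacetyl group as its sulfonamide. This is the standard way to α,β-unsaturated α′-diazo ketones and avoids exposing an electron-poor alkene to a diazoalkane.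

Step 5
Reactants: 10 benzyl (E)-5-diazo-3-methyl-4-oxopent-2-enoate; 5 ethynyl triisopropylsilyl ether
Product: 15 benzyl 2-hydroxy-6-methyl-4-[(triisopropylsilyl)oxy]benzoate, via vinylketene 11 (not isolated), via 4-alkenylcyclobutenone 12 (not isolated), via dienylketene 13 (not isolated), via cyclohexadienone 14 (not isolated)
Conditions: 5 (1.5 equiv), ClCH2CH2Cl (degassed), hν 254 nm (low-pressure Hg lamps, Vycor), rt; then 80 °C
Reagents that add atoms: none
Why: Light expels N2 from 10 and the alkenyl group shifts to the former diazo carbon (Wolff rearrangement, bond C5–C6) to give vinylketene 11; the polarised siloxyalkyne 5 then adds across the ketene C=C in a (2+2) cycloaddition (bonds C2–C3 and C4–C5) to give cyclobutenone 12. Heating opens 12 by 4π electrocyclic cleavage to dienylketene 13, which closes ring C by thermal 6π electrocyclisation (bond C1–C2) to dienone 14, and enolisation gives phenol 15. The closest known reaction type is the second-generation Danheiser benzannulation of α,β-unsaturated α′-diazo ketones with trialkylsiloxyalkynes, which gives resorcinol monosilyl ethers. Ring C is thus closed as a six-membered carbocycle by 6π electrocyclisation after the two alkyne carbons have been spliced in by the (2+2)/4π sequence. No stereocentre is created that survives, since the sp3 centres of 12 and 14 are erased by ring opening and enolisation. The step needs one regiochemical outcome in the (2+2) event, bonding of the unsubstituted alkyne carbon to the ketene carbonyl carbon; donation from the siloxy oxygen makes that carbon the nucleophilic terminus, so the silyloxy group ends meta to the new hydroxyl, with the ketene oxygen free at C2 and the alkyne oxygen silylated at C4. It also needs the ester to stay remote from the ketene, which the E geometry of 10 set in step 3 secures, so that closure of 11 through the ester oxygen to a 2-pyranone is geometrically barred.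

Step 6
Reactants: 16 2,3-dimethoxytoluene
Product: 18 3,4-dimethoxy-5-methylphenol, via aryl pinacol boronate 17 (not isolated)
Conditions: [Ir(OMe)(cod)]2 (1.5 mol %), 4,4′-di-tert-butyl-2,2′-bipyridine (3 mol %), B2pin2, THF, 80 °C; then KHSO5 (as 2KHSO5·KHSO4·K2SO4), acetone/H2O, rt
Reagents that add atoms: potassium peroxymonosulfate, [K+].[O-]S(=O)(=O)OO; bis(pinacolato)diboron, CC1(C)OB(B2OC(C)(C)C(C)(C)O2)OC1(C)C (boryl group retained only in 17)
Why: Iridium-catalysed C–H borylation is sterically controlled and should occur at the only ring C–H of 16 that has no ortho substituent. Oxidation of the C–B bond in the same flask gives the phenol.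

Step 7
Reactants: 18 3,4-dimethoxy-5-methylphenol
Product: 19 5-(benzyloxy)-1,2-dimethoxy-3-methylbenzene
Conditions: BnBr, K2CO3, DMF, rt
Reagents that add atoms: benzyl bromide, BrCc1ccccc1
Why: Williamson ether synthesis on an unhindered phenol. The benzyl ether is chosen so that it leaves in the final hydrogenolysis.

Step 8
Reactants: 19 5-(benzyloxy)-1,2-dimethoxy-3-methylbenzene
Product: 20 1-(benzyloxy)-2-bromo-4,5-dimethoxy-3-methylbenzene
Conditions: NBS, MeCN, 0 °C → rt
Reagents that add atoms: N-bromosuccinimide, O=C1CCC(=O)N1Br
Why: Electrophilic aromatic bromination. The position between benzyloxy and methyl is para to the conjugated 3-methoxy group and should be the most activated, while the site between two alkoxy groups is disfavoured, as is general for 1,3-dialkoxy-5-methylbenzenes.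

Step 9
Reactants: 20 1-(benzyloxy)-2-bromo-4,5-dimethoxy-3-methylbenzene
Product: 22 2-(benzyloxy)-4,5-dimethoxy-6-methylbenzoic acid, via aryllithium 21 (not isolated)
Conditions: n-BuLi, THF, −78 °C; CO2 (g), −78 °C → rt; then aq. HCl
Reagents that add atoms: carbon dioxide, O=C=O; n-butyllithium, [Li]CCCC (lithium retained only in 21)
Why: Bromine–lithium exchange followed by carboxylation of the aryllithium. Low temperature and immediate quenching keep the aryllithium from deprotonating the benzylic ether position.

Step 10
Reactants: 22 2-(benzyloxy)-4,5-dimethoxy-6-methylbenzoic acid; 23 2,4-dihydroxy-6-methylbenzaldehyde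
Product: 24 4-formyl-3-hydroxy-5-methylphenyl 2-(benzyloxy)-4,5-dimethoxy-6-methylbenzoate
Conditions: (CF3CO)2O, toluene, rt; then aq. NaHCO3
Reagents that add atoms: none
Why: Esterification through the mixed trifluoroacetic anhydride, the classical method for hindered 2,6-disubstituted benzoic acids in depside synthesis. The 2-hydroxyl of 23 is hydrogen-bonded to the aldehyde, so acylation should occur only at the 4-hydroxyl.

Step 11
Reactants: 24 4-formyl-3-hydroxy-5-methylphenyl 2-(benzyloxy)-4,5-dimethoxy-6-methylbenzoate
Product: 25 3-(benzyloxy)-4-formyl-5-methylphenyl 2-(benzyloxy)-4,5-dimethoxy-6-methylbenzoate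
Conditions: BnBr, K2CO3, DMF, 50 °C
Reagents that add atoms: benzyl bromide, BrCc1ccccc1
Why: Williamson benzylation of the chelated phenol, which needs DMF and gentle warming. The di-ortho-substituted aryl ester is expected to tolerate carbonate.

Step 12
Reactants: 25 3-(benzyloxy)-4-formyl-5-methylphenyl 2-(benzyloxy)-4,5-dimethoxy-6-methylbenzoate
Product: 26 2-(benzyloxy)-4-{[2-(benzyloxy)-4,5-dimethoxy-6-methylbenzoyl]oxy}-6-methylbenzoic acid
Conditions: NaClO2, NaH2PO4, 2-methyl-2-butene, t-BuOH/THF/H2O, rt
Reagents that add atoms: sodium chlorite, [Na+].[O-]Cl=O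
Why: Pinnick oxidation of the aromatic aldehyde under buffered conditions that leave aryl esters and benzyl ethers intact. The alkene scavenger removes hypochlorous acid before it can chlorinate the electron-rich rings.

Step 13
Reactants: 26 2-(benzyloxy)-4-{[2-(benzyloxy)-4,5-dimethoxy-6-methylbenzoyl]oxy}-6-methylbenzoic acid
Product: 27 2-(benzyloxy)-4-{[2-(benzyloxy)-4,5-dimethoxy-6-methylbenzoyl]oxy}-6-methylbenzoyl fluoride
Conditions: cyanuric fluoride, pyridine, CH2Cl2, −10 °C → rt
Reagents that add atoms: cyanuric fluoride, Fc1nc(F)nc(F)n1
Why: Conversion of a carboxylic acid to its acyl fluoride with cyanuric fluoride and pyridine. Acyl fluorides of hindered acids survive aqueous work-up yet remain reactive toward oxygen anions.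

Step 14
Reactants: 15 benzyl 2-hydroxy-6-methyl-4-[(triisopropylsilyl)oxy]benzoate; 27 2-(benzyloxy)-4-{[2-(benzyloxy)-4,5-dimethoxy-6-methylbenzoyl]oxy}-6-methylbenzoyl fluoride
Product: 28 benzyl 4-({2-(benzyloxy)-4-[(2-(benzyloxy)-4,5-dimethoxy-6-methylbenzoyl)oxy]-6-methylbenzoyl}oxy)-2-hydroxy-6-methylbenzoate
Conditions: CsF (1.2 equiv), DMF, 0 °C → rt; 27 (1.05 equiv)
Reagents that add atoms: none
Why: Fluoride-promoted desilylative acylation: fluoride cleaves the aryl O–Si bond to give the C4 phenoxide, which attacks the acyl fluoride, and the fluoride so released ends on silicon, so no amine or alkoxide base is present. The 2-hydroxyl of ring C is chelated to its ester and flanked by it, and should not be acylated.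

Step 15
Reactants: 28 benzyl 4-({2-(benzyloxy)-4-[(2-(benzyloxy)-4,5-dimethoxy-6-methylbenzoyl)oxy]-6-methylbenzoyl}oxy)-2-hydroxy-6-methylbenzoate
Product: 29 2-hydroxy-4-({2-hydroxy-4-[(2-hydroxy-4,5-dimethoxy-6-methylbenzoyl)oxy]-6-methylbenzoyl}oxy)-6-methylbenzoic acid
Conditions: H2 (1 atm), Pd/C (10 % Pd), EtOAc, rt
Reagents that add atoms: none
Why: Hydrogenolysis removes the benzyl ester and both benzyl ethers in one neutral operation. Aryl esters, methyl ethers and the salicylic acid unit are inert to these conditions at room temperature.

## Compound list

1 | trimethylsilylacetylene | C#C[Si](C)(C)C | starting material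
2 | lithium (trimethylsilyl)acetylide | [Li+].[C-]#C[Si](C)(C)C | intermediate
3 | lithium 2-(trimethylsilyl)ethynolate | [Li+].[O-]C#C[Si](C)(C)C | intermediate
4 | triisopropyl{[(trimethylsilyl)ethynyl]oxy}silane | C[Si](C)(C)C#CO[Si](C(C)C)(C(C)C)C(C)C | intermediate
5 | ethynyl triisopropylsilyl ether | C#CO[Si](C(C)C)(C(C)C)C(C)C | intermediate
6 | butane-2,3-dione | CC(=O)C(C)=O | starting material
7 | benzyl (triphenylphosphoranylidene)acetate | O=C(C=P(c1ccccc1)(c1ccccc1)c1ccccc1)OCc1ccccc1 | starting material
8 | benzyl (E)-3-methyl-4-oxopent-2-enoate | CC(=O)/C(C)=C/C(=O)OCc1ccccc1 | intermediate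
9 | benzyl (E)-7,7,7-trifluoro-3-methyl-4,6-dioxohept-2-enoate (trifluoroacetyl diketone, largely enolised) | O=C(CC(=O)/C(C)=C/C(=O)OCc1ccccc1)C(F)(F)F | intermediate
10 | benzyl (E)-5-diazo-3-methyl-4-oxopent-2-enoate | [N-]=[N+]=CC(=O)/C(C)=C/C(=O)OCc1ccccc1 | intermediate
11 | benzyl (2E)-3-methyl-5-oxopenta-2,4-dienoate (vinylketene) | O=C=C/C(C)=C/C(=O)OCc1ccccc1 | intermediate
12 | benzyl (2E)-3-{4-oxo-2-[(triisopropylsilyl)oxy]cyclobut-2-en-1-yl}but-2-enoate (racemic 4-alkenylcyclobutenone) | C/C(=C\C(=O)OCc1ccccc1)C1C(=O)C=C1O[Si](C(C)C)(C(C)C)C(C)C | intermediate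
13 | benzyl (2E,4E)-3-methyl-7-oxo-5-[(triisopropylsilyl)oxy]hepta-2,4,6-trienoate (dienylketene) | O=C=C/C(O[Si](C(C)C)(C(C)C)C(C)C)=C\C(C)=C\C(=O)OCc1ccccc1 | intermediate
14 | benzyl 2-methyl-6-oxo-4-[(triisopropylsilyl)oxy]cyclohexa-2,4-diene-1-carboxylate (racemic cyclohexadienone) | CC1=CC(O[Si](C(C)C)(C(C)C)C(C)C)=CC(=O)C1C(=O)OCc1ccccc1 | intermediate
15 | benzyl 2-hydroxy-6-methyl-4-[(triisopropylsilyl)oxy]benzoate | Cc1cc(O[Si](C(C)C)(C(C)C)C(C)C)cc(O)c1C(=O)OCc1ccccc1 | intermediate
16 | 2,3-dimethoxytoluene | Cc1cccc(OC)c1OC | starting material
17 | 2-(3,4-dimethoxy-5-methylphenyl)-4,4,5,5-tetramethyl-1,3,2-dioxaborolane (aryl pinacol boronate) | Cc1cc(B2OC(C)(C)C(C)(C)O2)cc(OC)c1OC | intermediate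
18 | 3,4-dimethoxy-5-methylphenol | Cc1cc(O)cc(OC)c1OC | intermediate
19 | 5-(benzyloxy)-1,2-dimethoxy-3-methylbenzene | Cc1cc(OCc2ccccc2)cc(OC)c1OC | intermediate
20 | 1-(benzyloxy)-2-bromo-4,5-dimethoxy-3-methylbenzene | COc1cc(OCc2ccccc2)c(Br)c(C)c1OC | intermediate
21 | [2-(benzyloxy)-4,5-dimethoxy-6-methylphenyl]lithium (aryllithium) | [Li]c1c(C)c(OC)c(OC)cc1OCc1ccccc1 | intermediate
22 | 2-(benzyloxy)-4,5-dimethoxy-6-methylbenzoic acid | COc1cc(OCc2ccccc2)c(C(=O)O)c(C)c1OC | intermediate
23 | 2,4-dihydroxy-6-methylbenzaldehyde | Cc1cc(O)cc(O)c1C=O | starting material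
24 | 4-formyl-3-hydroxy-5-methylphenyl 2-(benzyloxy)-4,5-dimethoxy-6-methylbenzoate | COc1cc(OCc2ccccc2)c(C(=O)Oc2cc(C)c(C=O)c(O)c2)c(C)c1OC | intermediate
25 | 3-(benzyloxy)-4-formyl-5-methylphenyl 2-(benzyloxy)-4,5-dimethoxy-6-methylbenzoate | COc1cc(OCc2ccccc2)c(C(=O)Oc2cc(C)c(C=O)c(OCc3ccccc3)c2)c(C)c1OC | intermediate
26 | 2-(benzyloxy)-4-{[2-(benzyloxy)-4,5-dimethoxy-6-methylbenzoyl]oxy}-6-methylbenzoic acid | COc1cc(OCc2ccccc2)c(C(=O)Oc2cc(C)c(C(=O)O)c(OCc3ccccc3)c2)c(C)c1OC | intermediate
27 | 2-(benzyloxy)-4-{[2-(benzyloxy)-4,5-dimethoxy-6-methylbenzoyl]oxy}-6-methylbenzoyl fluoride | COc1cc(OCc2ccccc2)c(C(=O)Oc2cc(C)c(C(F)=O)c(OCc3ccccc3)c2)c(C)c1OC | intermediate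
28 | benzyl 4-({2-(benzyloxy)-4-[(2-(benzyloxy)-4,5-dimethoxy-6-methylbenzoyl)oxy]-6-methylbenzoyl}oxy)-2-hydroxy-6-methylbenzoate | COc1cc(OCc2ccccc2)c(C(=O)Oc2cc(C)c(C(=O)Oc3cc(C)c(C(=O)OCc4ccccc4)c(O)c3)c(OCc3ccccc3)c2)c(C)c1OC | intermediate
29 | 2-hydroxy-4-({2-hydroxy-4-[(2-hydroxy-4,5-dimethoxy-6-methylbenzoyl)oxy]-6-methylbenzoyl}oxy)-6-methylbenzoic acid | COc1cc(O)c(C(=O)Oc2cc(C)c(C(=O)Oc3cc(C)c(C(=O)O)c(O)c3)c(O)c2)c(C)c1OC | target

## Step count and risk

Total: 15 steps. Longest linear sequence: 10 steps (steps 6 to 15, from 16 to 29). The ring C branch (steps 1–5) joins at step 14.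

Least certain steps:

**Step 5 (key step).**
- What may go wrong: photoisomerisation of the enone double bond before or after loss of nitrogen would bring the ester oxygen within reach of the ketene and divert material into pyranone formation. The vinylketene may also be captured by the phenol already formed, and the thermal conversion of the cyclobutenone may stop short. The siloxyalkyne is acid-sensitive and may be lost to adventitious protic impurities during irradiation.
- Fallback: this one gives up the de novo ring construction but keeps the end game. It sets out from aldehyde 23. Silylation of the unchelated 4-hydroxyl with i-Pr3SiCl and imidazole in DMF should give 2-hydroxy-6-methyl-4-[(triisopropylsilyl)oxy]benzaldehyde F1. Pinnick oxidation (NaClO2, NaH2PO4, 2-methyl-2-butene) should give 2-hydroxy-6-methyl-4-[(triisopropylsilyl)oxy]benzoic acid F2. Benzylation of the carboxylate alone (BnBr, KHCO3, DMF, rt) comes back to the route at 15.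

**Step 4.**
- What may go wrong: the lithium enolate of 8 faces a very electrophilic 4-oxo-enoate, so Michael self-condensation or deprotonation at the vinylic methyl group may compete with trifluoroacetylation.
- Fallback: this one avoids enolate chemistry and sets out from ylide 7. Wittig reaction with tert-butyl pyruvate should give 4-benzyl 1-tert-butyl (E)-2-methylbut-2-enedioate F3, purified from its Z isomer. CF3CO2H in CH2Cl2 removes the tert-butyl group to give (E)-4-(benzyloxy)-2-methyl-4-oxobut-2-enoic acid F4. Oxalyl chloride with catalytic DMF gives benzyl (E)-4-chloro-3-methyl-4-oxobut-2-enoate F5. Acylation of Me3SiCHN2 in MeCN/THF at 0 °C comes back to the route at 10. The temperature is kept low because the diazoalkane can also add across the alkene.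

**Step 2.**
- What may go wrong: methoxide may attack the oxygen-bound silicon as well, releasing the ynolate and hence a ketene that is lost to methanolysis. The small terminal siloxyalkyne may also be lost on concentration or may oligomerise on storage.
- Fallback: this one sets out from 4 and 10. Compound 4 is used directly in the photochemical benzannulation, where its silyl-bearing carbon is the nucleophilic terminus. This should give benzyl 2-hydroxy-6-methyl-3-(trimethylsilyl)-4-[(triisopropylsilyl)oxy]benzoate F6. Ipso-protodesilylation of this doubly oxygen-flanked arylsilane with CF3CO2H in CH2Cl2 at 0 °C comes back to the route at 15.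

**Step 14.**
- What may go wrong: attack of the phenoxide on the di-ortho-substituted aroyl fluoride may be slow. That would leave time for acyl exchange between the phenoxide and the aryl esters already present, for hydrolysis of the acyl fluoride by traces of water, or for a second acylation at the 2-hydroxyl.
- Fallback: this one bypasses 27 and sets out from 15 and 26. Bu4NF buffered with AcOH in THF at 0 °C should give benzyl 2,4-dihydroxy-6-methylbenzoate F7. Esterification of acid 26 with F7 through the mixed anhydride ((CF3CO)2O, toluene, rt), which suits hindered acids and selects the unchelated 4-hydroxyl, comes back to the route at 28.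

## Further compounds

F1 | step 5 | 2-hydroxy-6-methyl-4-[(triisopropylsilyl)oxy]benzaldehyde | Cc1cc(O[Si](C(C)C)(C(C)C)C(C)C)cc(O)c1C=O
F2 | step 5 | 2-hydroxy-6-methyl-4-[(triisopropylsilyl)oxy]benzoic acid | Cc1cc(O[Si](C(C)C)(C(C)C)C(C)C)cc(O)c1C(=O)O
F3 | step 4 | 4-benzyl 1-tert-butyl (E)-2-methylbut-2-enedioate | CC(C)(C)OC(=O)/C(C)=C/C(=O)OCc1ccccc1
F4 | step 4 | (E)-4-(benzyloxy)-2-methyl-4-oxobut-2-enoic acid | OC(=O)/C(C)=C/C(=O)OCc1ccccc1
F5 | step 4 | benzyl (E)-4-chloro-3-methyl-4-oxobut-2-enoate | ClC(=O)/C(C)=C/C(=O)OCc1ccccc1
F6 | step 2 | benzyl 2-hydroxy-6-methyl-3-(trimethylsilyl)-4-[(triisopropylsilyl)oxy]benzoate | Cc1cc(O[Si](C(C)C)(C(C)C)C(C)C)c([Si](C)(C)C)c(O)c1C(=O)OCc1ccccc1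
F7 | step 14 | benzyl 2,4-dihydroxy-6-methylbenzoate | Cc1cc(O)cc(O)c1C(=O)OCc1ccccc1
A1 | alternative 1 | 3-(benzyloxy)-4-iodo-5-methylphenyl 2-(benzyloxy)-4,5-dimethoxy-6-methylbenzoate | COc1cc(OCc2ccccc2)c(C(=O)Oc2cc(C)c(I)c(OCc3ccccc3)c2)c(C)c1OC
A2 | alternative 1 | benzyl 2,4-dihydroxy-6-methylbenzoate | Cc1cc(O)cc(O)c1C(=O)OCc1ccccc1
A3 | alternative 1 | benzyl 4-({2-(benzyloxy)-4-[(2-(benzyloxy)-4,5-dimethoxy-6-methylbenzoyl)oxy]-6-methylbenzoyl}oxy)-2-hydroxy-6-methylbenzoate | COc1cc(OCc2ccccc2)c(C(=O)Oc2cc(C)c(C(=O)Oc3cc(C)c(C(=O)OCc4ccccc4)c(O)c3)c(OCc3ccccc3)c2)c(C)c1OC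
A4 | alternative 2 | benzyl 3-oxobutanoate | CC(=O)CC(=O)OCc1ccccc1
A5 | alternative 2 | methyl (Z)-2-methoxybut-2-enoate | C/C=C(\OC)C(=O)OC
A6 | alternative 2 | benzyl trans-2-hydroxy-5-methoxy-6-methyl-4-oxocyclohex-1-ene-1-carboxylate (racemic, one enantiomer drawn) | O=C(OCc1ccccc1)C1=C(O)CC(=O)[C@H](OC)[C@H]1C
A7 | alternative 3 | (1Z)-1-methoxy-1,3-bis(trimethylsilyloxy)buta-1,3-diene | CO/C(O[Si](C)(C)C)=C/C(=C)O[Si](C)(C)C
A8 | alternative 3 | benzyl 2-(benzyloxy)-4-(but-2-ynoyloxy)-6-methylbenzoate | CC#CC(=O)Oc1cc(C)c(C(=O)OCc2ccccc2)c(OCc2ccccc2)c1
A9 | alternative 3 | benzyl 2-(benzyloxy)-4-[(2,4-dihydroxy-6-methylbenzoyl)oxy]-6-methylbenzoate | Cc1cc(O)cc(O)c1C(=O)Oc1cc(C)c(C(=O)OCc2ccccc2)c(OCc2ccccc2)c1
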